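**The curve.** With time the ochre run rises steeply and then bends: E reads 49.9% at 2.00 min, 60.6% at 4.00 min, and lies near 65.4% at 10.0 min, although 34.6% of the J is not in E. So the level is the landmark to reckon. Ochre's L can make 0.500 mM of living ends D against 1 mM of X, which removes D (termination). Blue, whose L at 1.10 mM is more than its X, climbs to 98.6%.

| flask | J | X | L | remark | time |
|---|---|---|---|---|---|
| ochre | 0.10 M | 1 mM | 0.5 mol% | run made earlier |  |
| teal | 0.10 M | 1 mM | 0.7 mol% | run made earlier |  |
| blue | 0.10 M | 1 mM | 1.1 mol% | run made earlier |  |
| green | 0.10 M | 2 mM | 0.5 mol% | run made earlier |  |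
| dawn | 0.10 M | 1.00 mM | 0.5 mol% | a single well-mixed tank run continuously and read at steady state, 150 min in it on average |  |
| midnight | 0.10 M | 1.00 mM | 0.5 mol% | a single well-mixed tank run continuously and read at steady state, 15 min in it on average |  |
| winter | 0.10 M | 1.00 mM | 0.5 mol% | everything together in a closed stirred flask, run for 15 min | 15 min |
| summer | 0.10 M (fed, over 15.0 min) | 1.00 mM | 0.5 mol% | a stirred flask in which J is dosed at a steady rate over 15.0 min without added volume, worked up at 15 min | 15 min |

| run | time / min | E / % |
|---|---|---|
| ochre | 2.00 | 49.9 |
| ochre | 4.00 | 60.6 |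
| ochre | 5.00 | 62.1 |
| ochre | 8.00 | 65.0 |
| ochre | 10.0 | 65.4 |
| teal | 1.00 | 44.7 |
| teal | 3.00 | 72.4 |
| teal | 6.00 | 80.8 |
| teal | 8.00 | 82.2 |
| teal | 12.0 | 83.7 |
| blue | 2.50 | 86.6 |
| blue | 5.00 | 95.4 |
| blue | 8.00 | 97.5 |
| blue | 10.0 | 98.7 |
| blue | 12.0 | 98.6 |
| green | 2.50 | 35.0 |
| green | 5.00 | 36.2 |
| green | 8.00 | 36.3 |
| green | 10.0 | 35.4 |
| green | 12.0 | 35.9 |

(readings scatter by 0.5 percentage points)

- in percentages every species weighs as the J in it: one Z counts as two
- the stated concentrations are those of everything mixed, before any reaction; amounts are the same in each set-up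
- what may be going on: J + L -> D + E; J + D -> E + D; D + X -> Q; J + E -> Z
- the feed brings no volume worth counting
- the earlier runs were made in a closed, stirred flask

- order of the set-ups by the amount of E at the outlet or at the end, in percent of the J put in, highest first (dawn / midnight / winter / summer)
- amount of E at the outlet or at the end, in percent of the J put in, dawn
- amount of E at the outlet or at the end, in percent of the J put in, midnight
- amount of E at the outlet or at the end, in percent of the J put in, winter
- amount of E at the outlet or at the end, in percent of the J put in, summer

**The level.** While D lives, J falls by growth and X by D + X → Q, both in proportion to D. So ln(J at start/J at end) = r·ln(X at start/X at end), and X ends lower by the L charged. Ochre gives r = 1.53: the reach, the fall in ln J per unit fall in ln X.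

**Going round.** We put r back into the other runs. Teal should level at 84.2% and reads 83.7%; green should level at 35.6% and reads 35.9%. Winter repeats ochre's charge, so our figure for it is ochre's level.

**The tank.** In dawn, at steady state, the feed takes the place of time, and the same two balances give (J grown)/J = r·(X fed − X)/X. With X down by the L charged, X lost and X left are equal, so J grown per J left is r, and with J + E → Z set aside, so that grown and left add up to the J fed, our figure for J grown is 60.5%. That is J grown, not E kept. No steady fall of E stands out of the scatter of 0.5 percentage points, but dawn holds its contents 150 min on average, ten times winter's 15 min, so we take our figure as a top for E.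

**The forecast.** The forecast gives winter > dawn > midnight > summer, with dawn 59.8% (53% to 62%) beside our own top figure, midnight 53.8%, winter 65.4% and summer 20%, and notes that “a slow loss could matter at 150 min”.

    J + L → D + E (k = 0.920 /M/s)
    J + D → E + D, rate k2*[D]*[J] (k = 24.0 /M/s)
    D + X → Q (k = 15.0 /M/s)
    J + E → Z (k = 0.00110 /M/s)

**The flask.** The order is winter > midnight > dawn > summer, with dawn 39.6%, midnight 51.5%, winter 64.8% and summer 21.3%. Dawn's outlet holds Z at 26.5% and J at 0.0339 M. One Z takes one E and one J, so J grown is E plus Z over two, 52.8%, and per J left that is 1.56 against r of 1.53. In a neighbour of winter with 0.12 mol% of L, X stands at 88% at 15.0 min, r gives 17.8% of J grown, and E stands at 17.3%.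

Readings and results are simulated for an exercise; noise was put on by code.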